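The flask holds less catalyst per litre than the summer run, 2.75 mM against 4.25 mM. So the target in the flask should isomerise more slowly.

the same everywhere: catalyst 2.5 mol%
- summer: substrate 0.17 M; partner 3 equiv; run made earlier
- flask: substrate 0.11 M; partner 3.00 equiv; time 10 h

summer run (percent of the substrate charged)

| time / min | target / % | isomer of the product / % |
|---|---|---|
| 10.0 | 20 | 1 |
| 20.0 | 28 | 2 |
| 30.0 | 31 | 6 |
| 40.0 | 35 | 11 |
| 50.0 | 34 | 13 |
| 60.0 | 32 | 14 |

(scatter of a reading: 1.5 percentage points)

- target is meant together with its crystals
- solid, in amounts per volume of the solution: crystals
- the earlier runs were read with a standard deviation of 1.5 percentage points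
- steps thought possible: substrate + partner <-> target; substrate + partner <-> isomer of the product; target + catalyst <-> isomer of the product + catalyst; partner -> decomposed reagent; crystals <-> target
- no earlier run changes the charge of catalyst; that part of a forecast is a guess

* share of target in target plus isomer of the product at 40 s
* share of target in target plus isomer of the product at 20 min
* share of target in target plus isomer of the product at 10 h

Read a rate from the summer run. Between 20.0 min and 40.0 min, isomer of the product rises from 2% to 11%, while target reads about 31%. Treat this as a pseudo-first-order step, which gives 0.871 h⁻¹. Scale it with [catalyst]. No earlier run tests that scaling, so it is a guess. This gives k, the isomerisation constant of the flask, the fraction of target turned into isomer of the product per hour: 0.564 h⁻¹.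

Now use a bench rule. While target builds up steadily, take [isomer of the product]/[target] as k·t divided by two. Work in powers of ten. At 20 min, log10(k·t) is −0.726, so the rule applies and gives the flask a share of 91.4%. At 10 h, log10(k·t) is 0.751. That time is 5.64 times 1/k, which is 1.77 h, so the rule has stopped working. I commit to no number at 10 h.

The forecast gives 95%, 90% and 60%, the last within 38% to 78%, on the ground that “isomerisation should have equilibrated”.

The flask gives 98.4%, 90.7% and 17.9%, so the last forecast stands 42 percentage points too high.

    substrate + partner ⇌ target (K = 3.90 L mol⁻¹, k = 3.20 L mol⁻¹ h⁻¹)
    substrate + partner ⇌ isomer of the product (K = 8.60 L mol⁻¹, k = 0.0440 L mol⁻¹ h⁻¹)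
    target + catalyst ⇌ isomer of the product + catalyst, rate k3*[catalyst]*[target] forward; the back reaction follows from the equilibrium constant (k = 160 L mol⁻¹ h⁻¹)
    partner → decomposed reagent (k = 0.930 h⁻¹)
    crystals ⇌ target, rate k5*(cs5 - [target]) while solid is left; crystals form when [target] > cs5 (solubility = 44.0 mM, k = 19.0 h⁻¹)

In the flask, target equals isomer of the product at 2.08 h, which is 1.17 times the 1/k estimated from the summer readings. With 1.5 mol% of catalyst, k becomes 0.338 h⁻¹, so the rule gives 94.7% at 20 min, and that neighbour flask gives 93.6%. At 10.0 h in the flask, target relaxes with substrate + partner in a half-life of 0.611 h, against 1.08 h with isomer of the product. By then substrate is back at 87.5% of its charge, and partner stands at 0.567% of its own.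

All runs are calculated on assumed constants, and the scatter is random.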